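**Assumption:** the SMILES is read as epiguibourtinidol-(4β→8)-epicatechin (upper unit 2R,3R,4R, i.e. 2,3-cis-3,4-trans; lower unit 2R,3R); the benzyl-protected acetophenone and aldehyde and (−)-epicatechin are taken as purchasable.

## Retrosynthetic overview

1. Target ⇐ hexa-O-benzyl dimer; global hydrogenolysis comes last.
2. C4–C8 interflavan bond ⇐ flavan-4-yl cation from a 4-methoxy-2,3-cis-flavan-3-ol (upper unit) plus C8 of tetra-O-benzyl-(−)-epicatechin (rings D, F, E bought intact).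
3. C3–O (cis to the 2-aryl group) and C4–O ⇐ bromohydrin → syn-epoxide → methanolysis of an (S)-flav-3-ene.
4. Key disconnection, O1–C2: ring C is closed by an enantioconvergent acid-catalysed C–O cyclisation of the racemic allylic alcohol from a 2'-hydroxychalcone. This one C–O bond fixes the absolute configuration of the whole upper unit.
5. Chalcone ⇐ Claisen–Schmidt condensation. Ring order: rings A and B bought, ring C formed in the key step, then C3/C4 oxygenation, then union with the preformed D/F/E unit.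

## Route

**Step 1**
Reactants: 1 1-[4-(benzyloxy)-2-hydroxyphenyl]ethan-1-one; 2 4-(benzyloxy)benzaldehyde
Product: 3 (E)-1-[4-(benzyloxy)-2-hydroxyphenyl]-3-[4-(benzyloxy)phenyl]prop-2-en-1-one
Conditions: KOH (50% aq), EtOH, rt, 36 h; then 1 M HCl, 0 °C
Reagents that add atoms: none
Why: Claisen–Schmidt aldol condensation of the acetophenone enolate with the non-enolisable aldehyde, dehydrating under thermodynamic control to the E-enone (no stereocentre).

**Step 2**
Reactants: 3 (E)-1-[4-(benzyloxy)-2-hydroxyphenyl]-3-[4-(benzyloxy)phenyl]prop-2-en-1-one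
Product: 5 (2S)-7-(benzyloxy)-2-[4-(benzyloxy)phenyl]-2H-chromene, via racemic allylic alcohol 4 (not isolated)
Conditions: NaBH4, CeCl3·7H2O, MeOH–THF, −20 °C; NaHCO3 work-up, solvent switch; then 3,3'-bis(2,4,6-triisopropylphenyl)-H8-BINOL N-triflylphosphoramide (5 mol%, antipode giving the 2S chromene), 5 Å MS, toluene–CH2Cl2 (4:1), −60 °C; Et3N quench
Reagents that add atoms: none
Why: Proposed new method: after Luche 1,2-reduction, the chiral strong Brønsted acid ionises both enantiomers of 4 to the same 1,3-diarylallyl cation (protonated vinyl ortho-quinone methide); its contact ion pair, with the phosphoramide anion hydrogen-bonded to the phenol O–H, collapses by 6-endo O1–C2 bond formation (formally an oxa-6π ring closure) on one face, closing ring C and setting C2 as S (which acid antipode gives S is fixed in the first run); the closest known reaction types are chiral Brønsted-acid contact-ion-pair intramolecular allylic etherification to 2H-chromenes and Pd-catalysed asymmetric 6-endo allylic etherification to 2-aryl-2H-chromenes, neither shown on a 4-unsubstituted secondary alcohol with two alkoxyaryl termini telescoped from a chalcone.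

**Step 3**
Reactants: 5 (2S)-7-(benzyloxy)-2-[4-(benzyloxy)phenyl]-2H-chromene
Product: 8 (2R,3R,4S)-7-(benzyloxy)-2-[4-(benzyloxy)phenyl]-4-methoxychroman-3-ol, via bromohydrin 6 (not isolated), via syn-epoxide 7 (not isolated)
Conditions: NBS, THF–H2O (4:1), 0 °C, dark; then K2CO3, MeOH, 0 °C → rt
Reagents that add atoms: water (O); methanol (CO)
Why: Bromohydrin formation, intramolecular Williamson epoxide closure and solvolytic epoxide opening: Br+ adds to C3 anti to the 2-aryl group and water opens trans at benzylic C4, the C4 alkoxide then displaces bromide by SN2 so the C3–O bond lands on the 2-aryl face (2,3-cis, 3R), and the 7-alkoxy-activated benzylic epoxide is methanolysed at C4 (trans major; either C4 epimer serves step 5).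

**Step 4**
Reactants: 9 (−)-epicatechin
Product: 10 (2R,3R)-5,7-bis(benzyloxy)-2-[3,4-bis(benzyloxy)phenyl]chroman-3-ol
Conditions: BnBr (4.4 equiv), K2CO3, DMF, −10 °C → rt, Ar
Reagents that add atoms: benzyl bromide (BrCc1ccccc1)
Why: Williamson ether synthesis in which the four phenols are alkylated selectively over the secondary 3-OH under carbonate base, the low temperature limiting C2 epimerisation (stereocentres untouched).

**Step 5**
Reactants: 8 (2R,3R,4S)-7-(benzyloxy)-2-[4-(benzyloxy)phenyl]-4-methoxychroman-3-ol; 10 (2R,3R)-5,7-bis(benzyloxy)-2-[3,4-bis(benzyloxy)phenyl]chroman-3-ol (3 equiv)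
Product: 11 (2R,3R,4R)-7-(benzyloxy)-2-[4-(benzyloxy)phenyl]-4-{(2R,3R)-5,7-bis(benzyloxy)-2-[3,4-bis(benzyloxy)phenyl]-3-hydroxychroman-8-yl}chroman-3-ol
Conditions: Me3SiOTf (0.2 equiv), CH2Cl2, −78 → −40 °C; Et3N quench
Reagents that add atoms: none
Why: Lewis-acid SN1 Friedel–Crafts alkylation in which the 7-alkoxy-stabilised flavan-4-yl cation is attacked by the most nucleophilic, least hindered C8 of 10 on the face anti to the 3-OH and the 2-aryl group, setting C4 as R (3,4-trans), as is general for 2,3-cis flavan-4-yl cations.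

**Step 6**
Reactants: 11 (2R,3R,4R)-7-(benzyloxy)-2-[4-(benzyloxy)phenyl]-4-{(2R,3R)-5,7-bis(benzyloxy)-2-[3,4-bis(benzyloxy)phenyl]-3-hydroxychroman-8-yl}chroman-3-ol
Product: 12 epiguibourtinidol-(4β→8)-epicatechin, (2R,3R,4R)-2-(4-hydroxyphenyl)-4-[(2R,3R)-2-(3,4-dihydroxyphenyl)-3,5,7-trihydroxychroman-8-yl]chromane-3,7-diol
Conditions: H2 (1 atm), Pd(OH)2/C, THF–MeOH–H2O (20:20:1), rt
Reagents that add atoms: none
Why: Catalytic hydrogenolysis of the six benzyl ethers under neutral conditions that leave the pyran C–O bonds, the interflavan bond and all five stereocentres untouched.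

## Compound list

1 | 1-[4-(benzyloxy)-2-hydroxyphenyl]ethan-1-one | CC(=O)c1ccc(OCc2ccccc2)cc1O | starting material
2 | 4-(benzyloxy)benzaldehyde | O=Cc1ccc(OCc2ccccc2)cc1 | starting material
3 | (E)-1-[4-(benzyloxy)-2-hydroxyphenyl]-3-[4-(benzyloxy)phenyl]prop-2-en-1-one | O=C(/C=C/c1ccc(OCc2ccccc2)cc1)c1ccc(OCc2ccccc2)cc1O | intermediate
4 | (E)-1-[4-(benzyloxy)-2-hydroxyphenyl]-3-[4-(benzyloxy)phenyl]prop-2-en-1-ol (racemic, not isolated) | OC(/C=C/c1ccc(OCc2ccccc2)cc1)c1ccc(OCc2ccccc2)cc1O | intermediate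
5 | (2S)-7-(benzyloxy)-2-[4-(benzyloxy)phenyl]-2H-chromene | C(c1ccccc1)Oc1ccc([C@H]2Oc3cc(OCc4ccccc4)ccc3C=C2)cc1 | intermediate
6 | (2R,3S,4R)-7-(benzyloxy)-2-[4-(benzyloxy)phenyl]-3-bromochroman-4-ol (not isolated) | C(c1ccccc1)Oc1ccc([C@H]2Oc3cc(OCc4ccccc4)ccc3[C@@H](O)[C@@H]2Br)cc1 | intermediate
7 | (1aR,2R,7bR)-5-(benzyloxy)-2-[4-(benzyloxy)phenyl]-1a,7b-dihydro-2H-oxireno[2,3-c]chromene, oxirane on the face of the 2-aryl group (not isolated) | C(c1ccccc1)Oc1ccc([C@H]2Oc3cc(OCc4ccccc4)ccc3[C@H]5O[C@@H]25)cc1 | intermediate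
8 | (2R,3R,4S)-7-(benzyloxy)-2-[4-(benzyloxy)phenyl]-4-methoxychroman-3-ol | C(c1ccccc1)Oc1ccc([C@H]2Oc3cc(OCc4ccccc4)ccc3[C@H](OC)[C@H]2O)cc1 | intermediate
9 | (−)-epicatechin, (2R,3R)-2-(3,4-dihydroxyphenyl)chromane-3,5,7-triol | Oc1cc(O)c2c(c1)O[C@H](c1ccc(O)c(O)c1)[C@H](O)C2 | starting material
10 | (2R,3R)-5,7-bis(benzyloxy)-2-[3,4-bis(benzyloxy)phenyl]chroman-3-ol | C(c1ccccc1)Oc1cc(OCc3ccccc3)c2c(c1)O[C@H](c1ccc(OCc3ccccc3)c(OCc3ccccc3)c1)[C@H](O)C2 | intermediate
11 | (2R,3R,4R)-7-(benzyloxy)-2-[4-(benzyloxy)phenyl]-4-{(2R,3R)-5,7-bis(benzyloxy)-2-[3,4-bis(benzyloxy)phenyl]-3-hydroxychroman-8-yl}chroman-3-ol | C(c1ccccc1)Oc1ccc([C@H]2Oc3cc(OCc4ccccc4)ccc3[C@H](c3c(OCc4ccccc4)cc(OCc4ccccc4)c4c3O[C@H](c3ccc(OCc5ccccc5)c(OCc5ccccc5)c3)[C@H](O)C4)[C@H]2O)cc1 | intermediate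
12 | epiguibourtinidol-(4β→8)-epicatechin, (2R,3R,4R)-2-(4-hydroxyphenyl)-4-[(2R,3R)-2-(3,4-dihydroxyphenyl)-3,5,7-trihydroxychroman-8-yl]chromane-3,7-diol | Oc1ccc([C@H]2Oc3cc(O)ccc3[C@H](c3c(O)cc(O)c4c3O[C@H](c3ccc(O)c(O)c3)[C@H](O)C4)[C@H]2O)cc1 | target

## Step count and risks

Total steps: 6. Longest linear sequence: 5 (steps 1, 2, 3, 5, 6); step 4 is the one-step side branch.

**Step 2 (proposed new step).** The risks are a racemic background cyclisation of the very labile alcohol 4 and acid-mediated re-ionisation of the product ether, both of which erode ee. The fallback uses known chemistry and sets out from 1. Condensation with N,N-dimethylformamide dimethyl acetal (neat, 95 °C) gives (E)-1-[4-(benzyloxy)-2-hydroxyphenyl]-3-(dimethylamino)prop-2-en-1-one F1. HCl in CH2Cl2 closes it to 7-(benzyloxy)-4H-chromen-4-one F2. Asymmetric conjugate addition of 4-(benzyloxy)phenylboronic acid (Pd(OCOCF3)2, t-BuPyOx antipode that delivers the 2S product, NH4PF6, H2O, ClCH2CH2Cl, 60 °C) gives (2S)-7-(benzyloxy)-2-[4-(benzyloxy)phenyl]chroman-4-one F3. NaBH4 in MeOH–THF reduces it to the cis alcohol (2S,4S)-7-(benzyloxy)-2-[4-(benzyloxy)phenyl]chroman-4-ol F4. Neutral syn-dehydration with Burgess reagent (THF, 50 °C) returns to the route at 5.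

**Step 3.** The risks are ring bromination of the alkoxyarenes, non-anti capture of the open benzylic cation (a cis-bromohydrin cannot close to the epoxide), and loss of the labile epoxide. The fallback sets out from 5. Hydroboration–oxidation (BH3·THF, then NaBO3·4H2O) anti to the 2-aryl group gives (2R,3S)-7-(benzyloxy)-2-[4-(benzyloxy)phenyl]chroman-3-ol F5. Dess–Martin oxidation gives (2R)-7-(benzyloxy)-2-[4-(benzyloxy)phenyl]chroman-3-one F6. Reduction with LiBH(s-Bu)3 (THF, −78 °C) from the face opposite the 2-aryl group gives the 2,3-cis alcohol (2R,3R)-7-(benzyloxy)-2-[4-(benzyloxy)phenyl]chroman-3-ol F7. Benzylic oxidation with DDQ in CH2Cl2–MeOH returns to the route at 8.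

**Step 5.** The risks are O-alkylation through the free 3-OH groups, C2 ring opening of the acid-labile upper unit, and over-condensation to trimers. The fallback sets out from 8 and replaces hard oxophilic activation with soft thiophilic activation. Exchange with benzyl mercaptan (BF3·OEt2, CH2Cl2, −78 °C) gives the bench-stable thioether (2R,3S,4S)-7-(benzyloxy)-2-[4-(benzyloxy)phenyl]-4-(benzylsulfanyl)chroman-3-ol F8. AgBF4 in THF–CH2Cl2 at 0 °C then activates it in the presence of 10 under near-neutral conditions, returning to the route at 11.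

## Further compounds

F1 | step 2 | (E)-1-[4-(benzyloxy)-2-hydroxyphenyl]-3-(dimethylamino)prop-2-en-1-one | CN(C)/C=C/C(=O)c1ccc(OCc2ccccc2)cc1O
F2 | step 2 | 7-(benzyloxy)-4H-chromen-4-one | O=c1ccoc2cc(OCc3ccccc3)ccc12
F3 | step 2 | (2S)-7-(benzyloxy)-2-[4-(benzyloxy)phenyl]chroman-4-one | C(c1ccccc1)Oc1ccc([C@H]2Oc3cc(OCc4ccccc4)ccc3C(=O)C2)cc1
F4 | step 2 | (2S,4S)-7-(benzyloxy)-2-[4-(benzyloxy)phenyl]chroman-4-ol | C(c1ccccc1)Oc1ccc([C@H]2Oc3cc(OCc4ccccc4)ccc3[C@@H](O)C2)cc1
F5 | step 3 | (2R,3S)-7-(benzyloxy)-2-[4-(benzyloxy)phenyl]chroman-3-ol | C(c1ccccc1)Oc1ccc([C@H]2Oc3cc(OCc4ccccc4)ccc3C[C@@H]2O)cc1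
F6 | step 3 | (2R)-7-(benzyloxy)-2-[4-(benzyloxy)phenyl]chroman-3-one | C(c1ccccc1)Oc1ccc([C@H]2Oc3cc(OCc4ccccc4)ccc3CC2=O)cc1
F7 | step 3 | (2R,3R)-7-(benzyloxy)-2-[4-(benzyloxy)phenyl]chroman-3-ol | C(c1ccccc1)Oc1ccc([C@H]2Oc3cc(OCc4ccccc4)ccc3C[C@H]2O)cc1
F8 | step 5 | (2R,3S,4S)-7-(benzyloxy)-2-[4-(benzyloxy)phenyl]-4-(benzylsulfanyl)chroman-3-ol | C(c1ccccc1)Oc1ccc([C@H]2Oc3cc(OCc4ccccc4)ccc3[C@H](SCc3ccccc3)[C@H]2O)cc1
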